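## Retrosynthetic overview

1. The C9–C10 bond is made last, by Suzuki union of a Z-iodoalkenyl epoxy-triol with a terpenyl E-vinylboronate. The single silyl group comes off in the same pot.
2. The C3 and C6 carbinols come from a reagent-controlled double CBS reduction of an epoxy-enedione, which is unmasked from an epoxy quinone bisketal.
3. Key move: a 1,4-dimethoxyarene is dearomatised at the anode to a prochiral quinone bisketal, and a vanadium epoxidation directed by the C7 hydroxyl then builds the oxirane on what was the benzene ring.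
4. C7 and the 8Z-iodoalkene come from an enantioselective mono-alkynylation of the symmetric 2,5-dimethoxyterephthalaldehyde (made from 1,4-dimethoxybenzene), followed by Red-Al/I2.
5. The terpene carbocycle is made separately in one step, by Shi epoxidation of geranyl acetate and a Ti(III) 6-endo radical cyclisation. Oxidation and boron–Takai olefination follow.

**Convention:** C1 is the oxirane carbon bearing the chain, C2 the oxirane CH, C3 CHOH, C4 C(CH2OH), C5 =CH and C6 CHOH. The chain is C7 (carbinol), C8=C9(Me), C10=C11. The terpene ring is C1' (CH), C2' (CMe2), C3' (CHOH) and C6' (C=CH2). β is the face of the oxirane oxygen and α is the opposite face.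

**Assumption:** (S,S)-ProPhenol is taken to deliver the alkynyl group to the Si face of the aryl aldehyde. If the first assay shows the opposite sense, the (R,R)-ligand is used.

## Route

Step 1
Reactants: 1 1,4-dimethoxybenzene
Product: 3 2,5-dimethoxyterephthalaldehyde, via 2,5-dilithio-1,4-dimethoxybenzene 2 (not isolated)
Conditions: n-BuLi (3 equiv), TMEDA, Et2O–hexane, 0 °C to rt; DMF; aq HCl
Reagents that add atoms: N,N-dimethylformamide, CN(C)C=O
Why: Double directed ortho-metalation (the second lithiation goes para to the first C–Li) followed by DMF formylation is the known one-pot entry to this symmetric dialdehyde, and no stereocentre is formed.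

Step 2
Reactants: 3 2,5-dimethoxyterephthalaldehyde; 4 propyne
Product: 6 (S)-4-(1-hydroxybut-2-yn-1-yl)-2,5-dimethoxybenzaldehyde, via methyl(prop-1-ynyl)zinc 5 (not isolated)
Conditions: 3 (2 equiv), Me2Zn, (S,S)-ProPhenol (20 mol%), Ph3PO (40 mol%), toluene, 0 °C; aq NH4Cl
Reagents that add atoms: none
Why: In this Zn–ProPhenol asymmetric alkynylation (Trost) the excess dialdehyde ensures that only one of the two equivalent formyl groups reacts, which breaks the symmetry, and the dinuclear zinc pocket delivers the alkynyl group to the Si face to set C7 as S.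

Step 3
Reactants: 6 (S)-4-(1-hydroxybut-2-yn-1-yl)-2,5-dimethoxybenzaldehyde
Product: 8 (S,Z)-1-[4-(hydroxymethyl)-2,5-dimethoxyphenyl]-3-iodobut-2-en-1-ol, via cyclic vinylalanate 7 (not isolated)
Conditions: Red-Al (3.5 equiv), THF, 0 °C to rt; I2, −78 °C; Rochelle salt
Reagents that add atoms: iodine, II
Why: Alkoxide-directed trans-hydroalumination (Corey/Denmark Red-Al–iodine protocol) places Al on C9 inside a five-membered ring, so iodinolysis with retention gives only the Z-iodoalkene, while the second formyl group is reduced to CH2OH in the same pot and C7 is untouched.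

Step 4
Reactants: 8 (S,Z)-1-[4-(hydroxymethyl)-2,5-dimethoxyphenyl]-3-iodobut-2-en-1-ol
Product: 9 (S,Z)-1-[4-(tert-butyldimethylsilyloxymethyl)-2,5-dimethoxyphenyl]-3-iodobut-2-en-1-ol
Conditions: TBSCl (1.05 equiv), imidazole, CH2Cl2, −20 °C
Reagents that add atoms: tert-butyldimethylsilyl chloride, CC(C)(C)[Si](C)(C)Cl
Why: This is a chemoselective silylation, because the unhindered primary benzylic alcohol reacts much faster than the flanked secondary carbinol, which must stay free as the directing group.

Step 5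
Reactants: 9 (S,Z)-1-[4-(tert-butyldimethylsilyloxymethyl)-2,5-dimethoxyphenyl]-3-iodobut-2-en-1-ol
Product: 10 (S,Z)-1-[4-(tert-butyldimethylsilyloxymethyl)-3,3,6,6-tetramethoxycyclohexa-1,4-dien-1-yl]-3-iodobut-2-en-1-ol
Conditions: Pt anode, undivided cell, 1% KOH/MeOH, 0 °C, constant current, 2.3 F/mol
Reagents that add atoms: methanol, CO
Why: Anodic methoxylation of a 1,4-dimethoxyarene (Swenton quinone bisketal synthesis) is a two-electron dearomatisation in basic methanol that the silyl ether, the vinyl iodide and the acid-labile carbinol should tolerate, and it gives a prochiral non-conjugated diene in which C7 is the only stereocentre.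

Step 6
Reactants: 10 (S,Z)-1-[4-(tert-butyldimethylsilyloxymethyl)-3,3,6,6-tetramethoxycyclohexa-1,4-dien-1-yl]-3-iodobut-2-en-1-ol
Product: 11 (S,Z)-1-[4-(tert-butyldimethylsilyloxymethyl)-2,2,5,5-tetramethoxy-7-oxabicyclo[4.1.0]hept-3-en-1-yl]-3-iodobut-2-en-1-ol (oxirane O β; C1 and C2 as in the target)
Conditions: VO(acac)2 (5 mol%), TBHP (1.5 equiv, decane), CH2Cl2, 0 °C to rt
Reagents that add atoms: tert-butyl hydroperoxide, CC(C)(C)OO
Why: Proposed new method: hydroxyl-directed VO(acac)2/TBHP epoxidation (Sharpless–Michaelson type) has not been run on a quinone bisketal, but C1=C2 is here an ordinary trisubstituted allylic-alcohol olefin no longer conjugated to a carbonyl, C4=C5 has no free OH, the iodo-olefin is deactivated by iodine and by the A1,3 strain of its Z substituent, and the bulky C6 ketal geminal to the carbinol enforces the A1,2-strain transition state (C7–H towards C6, O–C7–C1=C2 about 45°) that gives the erythro epoxy alcohol, which is the C1/C2 configuration of the target.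

Step 7
Reactants: 11 epoxy bisketal
Product: 12 1-[(S,Z)-1-hydroxy-3-iodobut-2-enyl]-4-(tert-butyldimethylsilyloxymethyl)-7-oxabicyclo[4.1.0]hept-3-ene-2,5-dione (oxirane O β)
Conditions: montmorillonite K10, wet CH2Cl2, 0 °C to rt
Reagents that add atoms: water, O
Why: Acid-clay ketal hydrolysis (the method used for epoxy quinone monoketals) should work because both ketals are allylic to C4=C5 and ionise under conditions too mild to open the oxirane or cleave the TBS ether, and no stereocentre changes.

Step 8
Reactants: 12 epoxy-enedione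
Product: 13 1-[(S,Z)-1-hydroxy-3-iodobut-2-enyl]-4-(tert-butyldimethylsilyloxymethyl)-7-oxabicyclo[4.1.0]hept-3-ene-2,5-diol (oxirane O β; 3-OH and 6-OH α)
Conditions: (R)-Me-CBS (0.4 equiv), catecholborane (4 equiv), toluene–CH2Cl2, −78 °C; MeOH, aq NaHCO3
Reagents that add atoms: none
Why: In this Corey–Bakshi–Shibata reduction under reagent control the larger flank at both carbonyls (C4 with its CH2OTBS at C3=O, quaternary C1 at C6=O) lies in the same rotational sense, so the single (R)-catalyst delivers hydride to the β face of both and sets C3 and C6 as the cis-diol anti to the oxirane, with the 1,2-selectivity typical of catecholborane.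

Step 9
Reactants: 14 geranyl acetate
Product: 15 (2E)-5-[(2R)-3,3-dimethyloxiran-2-yl]-3-methylpent-2-en-1-yl acetate
Conditions: D-fructose-derived Shi ketone (30 mol%), Oxone, K2CO3, Bu4NHSO4, MeCN–DMM–borate buffer, 0 °C
Reagents that add atoms: potassium peroxymonosulfate (Oxone), [K+].[O-]S(=O)(=O)OO
Why: In the Shi asymmetric epoxidation the dioxirane attacks the electron-rich 6,7-olefin (the 2,3-olefin is deactivated by the allylic acetate) through the spiro transition state to give the R epoxide.

Step 10
Reactants: 15 (R)-6,7-epoxygeranyl acetate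
Product: 17 [(1S,3R)-3-hydroxy-2,2-dimethyl-6-methylidenecyclohexyl]methanol, via TMS ether acetate 16 (not isolated)
Conditions: Cp2TiCl2 (20 mol%), Mn, TMSCl, 2,4,6-collidine, THF, rt; filter; K2CO3 (cat.), MeOH, rt
Reagents that add atoms: none
Why: The titanocene(III)-catalysed epoxide opening and 6-endo radical cyclisation (Nugent–RajanBabu, Barrero–Cuerva–Oltra) runs through a chair with OTi and CH2OAc equatorial, so C3' keeps the epoxide configuration and C1' is set cis to it, β-hydride elimination gives the exocyclic methylene, and methanolysis then removes the TMS and acetyl groups.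

Step 11
Reactants: 17 [(1S,3R)-3-hydroxy-2,2-dimethyl-6-methylidenecyclohexyl]methanol
Product: 18 (1S,3R)-3-hydroxy-2,2-dimethyl-6-methylidenecyclohexane-1-carbaldehyde
Conditions: TEMPO (10 mol%), PhI(OAc)2 (1.1 equiv), CH2Cl2, 0 °C to rt
Reagents that add atoms: none
Why: TEMPO/PhI(OAc)2 oxidation is selective for the primary over the hindered secondary alcohol and is mild enough not to epimerise C1' or conjugate the β,γ-olefin.

Step 12
Reactants: 18 (1S,3R)-3-hydroxy-2,2-dimethyl-6-methylidenecyclohexane-1-carbaldehyde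
Product: 19 (1R,3S)-2,2-dimethyl-4-methylidene-3-[(E)-2-(4,4,5,5-tetramethyl-1,3,2-dioxaborolan-2-yl)ethenyl]cyclohexan-1-ol
Conditions: CrCl2 (8 equiv), LiI (4 equiv), Cl2CHBpin (2 equiv), THF, rt
Reagents that add atoms: 2-(dichloromethyl)-4,4,5,5-tetramethyl-1,3,2-dioxaborolane, ClC(Cl)B1OC(C)(C)C(C)(C)O1
Why: The Takai–Utimoto boron olefination with a gem-dichromium reagent is E-selective, essentially non-basic and tolerant of a free hydroxyl, so the α-stereocentre survives.

Step 13
Reactants: 13 Z-iodoalkenyl epoxy-triol TBS ether; 19 terpenyl E-vinylboronate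
Product: 21 CNP0357844.1 (target), via TBS ether 20 (not isolated)
Conditions: Pd(dppf)Cl2 (8 mol%), K3PO4 (3 equiv), degassed THF–H2O, rt; then TBAF/AcOH (1.5 equiv each), THF, 0 °C to rt
Reagents that add atoms: none
Why: Suzuki–Miyaura coupling of two alkenyl partners proceeds with retention at both olefins (8Z from 13, 10E from 19) at room temperature under a base mild enough for the epoxy triol, and buffered fluoride then cleaves the only silyl ether.

## Compound list

1 | 1,4-dimethoxybenzene | COc1ccc(OC)cc1 | starting material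
2 | 2,5-dilithio-1,4-dimethoxybenzene | COc1cc([Li])c(OC)cc1[Li] | intermediate
3 | 2,5-dimethoxyterephthalaldehyde | COc1cc(C=O)c(OC)cc1C=O | intermediate
4 | propyne | CC#C | starting material
5 | methyl(prop-1-ynyl)zinc | C[Zn]C#CC | intermediate
6 | (S)-4-(1-hydroxybut-2-yn-1-yl)-2,5-dimethoxybenzaldehyde | CC#C[C@H](O)c1cc(OC)c(C=O)cc1OC | intermediate
7 | cyclic vinylalanate (disodium salt, Al on C9 and on the C7 oxygen) | [Na+].[Na+].COCCO[Al-]1(OCCOC)O[C@@H](C=C1C)c1cc(OC)c(C[O-])cc1OC | intermediate
8 | (S,Z)-1-[4-(hydroxymethyl)-2,5-dimethoxyphenyl]-3-iodobut-2-en-1-ol | I/C(C)=C\[C@H](O)c1cc(OC)c(CO)cc1OC | intermediate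
9 | primary TBS ether of 8 | I/C(C)=C\[C@H](O)c1cc(OC)c(CO[Si](C)(C)C(C)(C)C)cc1OC | intermediate
10 | quinone bisketal (C7 S) | I/C(C)=C\[C@H](O)C1=CC(OC)(OC)C(CO[Si](C)(C)C(C)(C)C)=CC1(OC)OC | intermediate
11 | epoxy bisketal (oxirane β, erythro to 7-OH) | I/C(C)=C\[C@H](O)[C@]12O[C@H]1C(OC)(OC)C(CO[Si](C)(C)C(C)(C)C)=CC2(OC)OC | intermediate
12 | epoxy-enedione | I/C(C)=C\[C@H](O)[C@]12O[C@H]1C(=O)C(CO[Si](C)(C)C(C)(C)C)=CC2=O | intermediate
13 | epoxy-triol TBS ether (3-OH and 6-OH α) | I/C(C)=C\[C@H](O)[C@]12O[C@H]1[C@H](O)C(CO[Si](C)(C)C(C)(C)C)=C[C@@H]2O | intermediate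
14 | geranyl acetate | CC(C)=CCC/C(C)=C/COC(C)=O | starting material
15 | (R)-6,7-epoxygeranyl acetate | CC1(C)O[C@@H]1CC/C(C)=C/COC(C)=O | intermediate
16 | [(1S,3R)-2,2-dimethyl-6-methylidene-3-(trimethylsilyloxy)cyclohexyl]methyl acetate | C=C1CC[C@@H](O[Si](C)(C)C)C(C)(C)[C@H]1COC(C)=O | intermediate
17 | [(1S,3R)-3-hydroxy-2,2-dimethyl-6-methylidenecyclohexyl]methanol | C=C1CC[C@@H](O)C(C)(C)[C@H]1CO | intermediate
18 | (1S,3R)-3-hydroxy-2,2-dimethyl-6-methylidenecyclohexane-1-carbaldehyde | C=C1CC[C@@H](O)C(C)(C)[C@H]1C=O | intermediate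
19 | terpenyl E-vinylboronate (C1' S, C3' R) | C=C1CC[C@@H](O)C(C)(C)[C@H]1/C=C/B1OC(C)(C)C(C)(C)O1 | intermediate
20 | TBS ether of the target (on the C4 CH2OH) | C=C1CC[C@@H](O)C(C)(C)[C@H]1/C=C/C(C)=C\[C@H](O)[C@]12O[C@H]1[C@H](O)C(CO[Si](C)(C)C(C)(C)C)=C[C@@H]2O | intermediate
21 | (1R,2S,5R,6S)-1-{(1S,2Z,4E)-1-hydroxy-5-[(1S,3R)-3-hydroxy-2,2-dimethyl-6-methylidenecyclohexyl]-3-methylpenta-2,4-dienyl}-4-(hydroxymethyl)-7-oxabicyclo[4.1.0]hept-3-ene-2,5-diol | C=C1CC[C@@H](O)C(C)(C)[C@H]1/C=C/C(C)=C\[C@H](O)[C@]12O[C@H]1[C@H](O)C(CO)=C[C@@H]2O | target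

## Step count and risks

Total step count: 13. Longest linear sequence: 9 (steps 1–8, then 13).

**Step 6 (directed epoxidation of the bisketal).**
- The four flanking methoxy groups may make C1=C2 too electron-poor, or vanadium may only oxidise the bis-allylic carbinol.
- The fallback leaves the route at 9 and returns at 12, so it also covers trouble in steps 5 and 7.
- CAN in MeCN–H2O at 0 °C removes both methyl groups and gives the (S,Z)-2-(1-hydroxy-3-iodobut-2-enyl)-5-(tert-butyldimethylsilyloxymethyl)-1,4-benzoquinone F1.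
- The sodium alkoxide of that quinone is then epoxidised from within by trityl hydroperoxide (NaHMDS, matched diisopropyl tartrate, toluene, −50 °C).
- This is a nucleophilic Weitz–Scheffer-type epoxidation tied to the only free hydroxyl, and it lands directly on 12.

**Step 8 (double CBS reduction against the substrate bias).**
- Hydride normally attacks α,β-epoxy ketones anti to the oxirane, so the catalyst may not override this preference, above all at C3.
- The fallback leaves at 12 and returns at 13, and it uses the innate bias rather than fighting it.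
- TESOTf/2,6-lutidine gives the 7-O-triethylsilyl epoxy-enedione F2.
- Luche reduction (NaBH4, CeCl3, MeOH, −78 °C) gives the all-β syn,syn-diol F3.
- A double Mitsunobu inversion (4-nitrobenzoic acid, PPh3, DIAD, toluene, 0 °C) gives the α,α-bis(4-nitrobenzoate) F4.
- K2CO3/MeOH followed by PPTS/MeOH removes the esters and the TES group and gives 13.

**Step 13 (coupling of a hindered Z-iodide that carries a base-sensitive epoxy triol).**
- Payne migration or protodeboronation could compete with the coupling.
- The fallback changes the order of events. It leaves at 9 and 19 and returns at 20.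
- The same Suzuki coupling is run on the robust arene and gives the full-skeleton dimethoxyarene F5.
- The dearomatisation sequence is then applied late: anodic methoxylation gives the full-skeleton quinone bisketal F6.
- VO(acac)2/TBHP gives the full-skeleton epoxy bisketal F7.
- K10 clay gives the full-skeleton epoxy-enedione F8.
- (R)-CBS/catecholborane then gives 20, which is desilylated as in step 13.

## Further compounds

F1 | step 6 | (S,Z)-2-(1-hydroxy-3-iodobut-2-enyl)-5-(tert-butyldimethylsilyloxymethyl)-1,4-benzoquinone | I/C(C)=C\[C@H](O)C1=CC(=O)C(CO[Si](C)(C)C(C)(C)C)=CC1=O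
F2 | step 8 | 7-O-triethylsilyl epoxy-enedione | I/C(C)=C\[C@H](O[Si](CC)(CC)CC)[C@]12O[C@H]1C(=O)C(CO[Si](C)(C)C(C)(C)C)=CC2=O
F3 | step 8 | all-β syn,syn-diol | I/C(C)=C\[C@H](O[Si](CC)(CC)CC)[C@]12O[C@H]1[C@@H](O)C(CO[Si](C)(C)C(C)(C)C)=C[C@H]2O
F4 | step 8 | α,α-bis(4-nitrobenzoate) | I/C(C)=C\[C@H](O[Si](CC)(CC)CC)[C@]12O[C@H]1[C@H](OC(=O)c1ccc(cc1)[N+](=O)[O-])C(CO[Si](C)(C)C(C)(C)C)=C[C@@H]2OC(=O)c1ccc(cc1)[N+](=O)[O-]
F5 | step 13 | full-skeleton dimethoxyarene | C=C1CC[C@@H](O)C(C)(C)[C@H]1/C=C/C(C)=C\[C@H](O)c1cc(OC)c(CO[Si](C)(C)C(C)(C)C)cc1OC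
F6 | step 13 | full-skeleton quinone bisketal | C=C1CC[C@@H](O)C(C)(C)[C@H]1/C=C/C(C)=C\[C@H](O)C1=CC(OC)(OC)C(CO[Si](C)(C)C(C)(C)C)=CC1(OC)OC
F7 | step 13 | full-skeleton epoxy bisketal | C=C1CC[C@@H](O)C(C)(C)[C@H]1/C=C/C(C)=C\[C@H](O)[C@]12O[C@H]1C(OC)(OC)C(CO[Si](C)(C)C(C)(C)C)=CC2(OC)OC
F8 | step 13 | full-skeleton epoxy-enedione | C=C1CC[C@@H](O)C(C)(C)[C@H]1/C=C/C(C)=C\[C@H](O)[C@]12O[C@H]1C(=O)C(CO[Si](C)(C)C(C)(C)C)=CC2=O
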